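**Retrosynthetic overview**
1. Euchrenone a3 is taken back to its tris-TBS ether. Buffered desilylation is the only operation carried out once the stereocentre exists.
2. Ring C is opened at C3–C4. The unit C4(=O)–C3H2–C2H is the formal adduct of a formyl C–H bond across a C2=C3 alkene. The precursor is therefore an achiral benzaldehyde with an aryl 1-arylvinyl ether ortho to the formyl group. One enantioselective rhodium-catalysed 6-endo hydroacylation closes ring C, sets the ketone oxidation level and sets C2.
3. Enabling feature: C4 is a carbonyl carbon on C4a of ring A, and C3 is an unsubstituted CH2. C2 carries only O1, ring B and H, and O1 sits on C8a ortho to C4a. The alkene is thus 1,1-disubstituted, has no allylic hydrogen, and is held next to the formyl C–H. Ring A is symmetric about the C4a–C7 axis, so either ortho oxygen can become O1.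
4. The enol ether comes from an aryl ester: O1–C2 by esterification and C3 by carbonyl methylenation, with the formyl group masked as a dimethyl acetal.
5. The ester divides into a ring A aldehyde (double C-prenylation of 2,4,6-trihydroxybenzaldehyde) and a ring B chromene acid (from resorcinol). Ring order: the pyran ring of the chromene first, ring C last.

Key step: step 11

In the hydroacylation the enantiomer of the ligand is chosen so that the (2S)-product is formed.

**Step 1**
Reactants: 1 resorcinol; 2 3-methylbut-2-enoic acid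
Product: 3 7-hydroxy-2,2-dimethylchroman-4-one
Conditions: P2O5, MeSO3H (Eaton's reagent), 70 °C
Reagents that add atoms: none
Why: Friedel–Crafts acylation of resorcinol at C4, followed in the same pot by oxa-Michael closure of the ortho phenol onto the β,β-dimethyl enone, should give only the linear 7-hydroxychromanone, whereas direct chromenylation of a 2,4-dihydroxybenzoyl compound would give the angular isomer.

**Step 2**
Reactants: 3 7-hydroxy-2,2-dimethylchroman-4-one
Product: 5 2,2-dimethyl-2H-chromen-7-ol, via chroman-4-ol 4 (not isolated)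
Conditions: LiAlH4, THF, 0 °C to reflux; then 2 M HCl, 0 °C to rt
Reagents that add atoms: none
Why: Hydride reduction of the aryl ketone gives the benzylic alcohol 4, whose acid-catalysed E1 dehydration is assisted by the para 7-hydroxy group and should give the 2H-chromene on work-up.

**Step 3**
Reactants: 5 2,2-dimethyl-2H-chromen-7-ol
Product: 6 7-hydroxy-2,2-dimethyl-2H-chromene-6-carbaldehyde
Conditions: MgCl2, Et3N, (CH2O)n, MeCN, reflux; aq NH4Cl work-up
Reagents that add atoms: paraformaldehyde (as formaldehyde), C=O
Why: Casnati–Skattebøl ortho-formylation through the magnesium phenoxide should attack C6 rather than C8, which is flanked by two oxygen substituents, and a second formaldehyde takes up hydride from the hydroxymethyl intermediate.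

**Step 4**
Reactants: 6 7-hydroxy-2,2-dimethyl-2H-chromene-6-carbaldehyde
Product: 7 7-(tert-butyldimethylsilyloxy)-2,2-dimethyl-2H-chromene-6-carbaldehyde
Conditions: TBSCl, imidazole, DMF, rt
Reagents that add atoms: tert-butyldimethylsilyl chloride, CC(C)(C)[Si](C)(C)Cl
Why: Standard silyl ether formation caps the phenol so that it survives chlorite oxidation, carbodiimide coupling and the titanium reagent and can be removed with fluoride at the end.

**Step 5**
Reactants: 7 7-(tert-butyldimethylsilyloxy)-2,2-dimethyl-2H-chromene-6-carbaldehyde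
Product: 8 7-(tert-butyldimethylsilyloxy)-2,2-dimethyl-2H-chromene-6-carboxylic acid
Conditions: NaClO2, NaH2PO4, 2-methylbut-2-ene (excess), t-BuOH/H2O, 0 °C to rt
Reagents that add atoms: sodium chlorite, [Na+].[O-]Cl=O
Why: Pinnick oxidation converts the aldehyde into the acid at mildly acidic pH, and the excess of 2-methylbut-2-ene traps hypochlorous acid before it can reach the chromene alkene.

**Step 6**
Reactants: 9 2,4,6-trihydroxybenzaldehyde; 10 1-bromo-3-methylbut-2-ene (prenyl bromide, 2.1 equiv)
Product: 11 2,4,6-trihydroxy-3,5-bis(3-methylbut-2-en-1-yl)benzaldehyde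
Conditions: KOH, H2O, 0 °C to rt
Reagents that add atoms: none
Why: Base-mediated aromatic C-alkylation of the ambident phloroglucinaldehyde anion, the reaction type used for C-prenylation of acylphloroglucinols, should fill the only two free ring positions C3 and C5.

**Step 7**
Reactants: 11 2,4,6-trihydroxy-3,5-bis(3-methylbut-2-en-1-yl)benzaldehyde
Product: 12 4,6-bis(tert-butyldimethylsilyloxy)-2-hydroxy-3,5-bis(3-methylbut-2-en-1-yl)benzaldehyde
Conditions: TBSCl (2.1 equiv), imidazole, DMF, 0 °C
Reagents that add atoms: tert-butyldimethylsilyl chloride, CC(C)(C)[Si](C)(C)Cl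
Why: Silylation should stop after two groups because the last ortho hydroxyl is locked in a hydrogen bond to the formyl oxygen, and since the two ortho hydroxyls are equivalent by symmetry only one bis-silyl ether can form.

**Step 8**
Reactants: 12 4,6-bis(tert-butyldimethylsilyloxy)-2-hydroxy-3,5-bis(3-methylbut-2-en-1-yl)benzaldehyde; 8 7-(tert-butyldimethylsilyloxy)-2,2-dimethyl-2H-chromene-6-carboxylic acid
Product: 13 3,5-bis(tert-butyldimethylsilyloxy)-2-formyl-4,6-bis(3-methylbut-2-en-1-yl)phenyl 7-(tert-butyldimethylsilyloxy)-2,2-dimethyl-2H-chromene-6-carboxylate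
Conditions: DCC, DMAP, CH2Cl2, 0 °C to rt
Reagents that add atoms: none
Why: Steglich esterification, the standard way to hindered depside-type aryl esters, forms the future O1–C2 bond at the only free phenol.

**Step 9**
Reactants: 13 the formyl aryl ester
Product: 14 3,5-bis(tert-butyldimethylsilyloxy)-2-(dimethoxymethyl)-4,6-bis(3-methylbut-2-en-1-yl)phenyl 7-(tert-butyldimethylsilyloxy)-2,2-dimethyl-2H-chromene-6-carboxylate
Conditions: MeOSiMe3 (2.5 equiv), TMSOTf (5 mol %), CH2Cl2, −78 °C; pyridine quench
Reagents that add atoms: methoxytrimethylsilane, CO[Si](C)(C)C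
Why: Aprotic Noyori-type acetalisation with an alkoxysilane and catalytic silyl triflate masks the formyl group without protic acid or free methanol, so the prenyl groups, silyl ethers and aryl ester should survive.

**Step 10**
Reactants: 14 the acetal aryl ester
Product: 16 4,6-bis(tert-butyldimethylsilyloxy)-2-({1-[7-(tert-butyldimethylsilyloxy)-2,2-dimethyl-2H-chromen-6-yl]ethenyl}oxy)-3,5-bis(3-methylbut-2-en-1-yl)benzaldehyde, via enol ether acetal 15 (not isolated)
Conditions: Cp2TiMe2, toluene, 75 °C, dark; filtration through basic alumina; then THF/acetate buffer pH 5, 0 °C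
Reagents that add atoms: bis(cyclopentadienyl)dimethyltitanium Cp2TiMe2, [CH3-].[CH3-].[Ti+4].c1cc[cH-]c1.c1cc[cH-]c1; water, O
Why: Petasis methylenation, a reaction type established for aryl benzoates, installs C3 under neutral conditions, and the acetal on the 2,4,6-trioxygenated ring should then ionise far faster than the aryl enol ether is protonated at carbon, which allows selective hydrolysis at pH 5.

**Step 11**
Reactants: 16 the aldehyde enol ether
Product: 17 (2S)-5,7-bis(tert-butyldimethylsilyloxy)-2-[7-(tert-butyldimethylsilyloxy)-2,2-dimethyl-2H-chromen-6-yl]-6,8-bis(3-methylbut-2-en-1-yl)chroman-4-one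
Conditions: [Rh(cod)Cl]2 (5 mol %), DTBM-SEGPHOS (10 mol %, the antipode that gives the drawn configuration), NaB[3,5-(CF3)2C6H3]4 (10 mol %), 1,4-dioxane, 80 °C
Reagents that add atoms: none
Why: Proposed new method: the cationic bisphosphine complex of monovalent rhodium should insert into the formyl C–H bond of 16, bind the only alkene within reach (C2=C3, held ortho to the formyl group through O1), deliver hydride to C2 to give a seven-membered acyl alkyl rhodacycle of trivalent rhodium, and close the C3–C4 bond by reductive elimination. The closest known reaction type is the enantioselective rhodium-catalysed endo hydroacylation of ortho-allylbenzaldehydes bearing a 1,1-disubstituted alkene, which gives 3-substituted tetralones; new here is the oxygen atom in place of the benzylic CH2, that is, an aryl 1-arylvinyl ether as the alkene partner. Ring C closes in a 6-endo-trig mode, because the 5-exo alternative would need a tertiary alkyl rhodium centre at C2 and would build a quaternary carbon. The single stereocentre C2 is set in the hydride insertion, where the axially chiral ligand decides which face of C2=C3 is bound, and no later step touches it. The step needs chemoselectivity over the two prenyl alkenes and the chromene alkene, secured by their higher substitution and their distance from the formyl group, and it needs freedom from alkene isomerisation, secured because C2 carries only O1 and ring B and so has no allylic hydrogen. The neutral medium should leave both the acid-labile enol ether and the base-labile flavanone intact.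

**Step 12**
Reactants: 17 the tris-TBS flavanone
Product: 18 euchrenone a3, (2S)-5,7-dihydroxy-2-(7-hydroxy-2,2-dimethyl-2H-chromen-6-yl)-6,8-bis(3-methylbut-2-en-1-yl)chroman-4-one
Conditions: TBAF (3.3 equiv), AcOH (3.6 equiv), THF, 0 °C
Reagents that add atoms: none
Why: Fluoride cleavage of the three aryl silyl ethers, buffered with acetic acid, avoids both the free phenoxide or enolate that would open ring C by retro-oxa-Michael reaction and the strong acid that would ionise C2–O1 or cyclise the prenyl groups, so C2 should keep its configuration.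

**Compound list**
1 | resorcinol | Oc1cccc(O)c1 | starting material
2 | 3-methylbut-2-enoic acid | CC(C)=CC(=O)O | starting material
3 | 7-hydroxy-2,2-dimethylchroman-4-one | CC1(C)CC(=O)c2ccc(O)cc2O1 | intermediate
4 | 2,2-dimethylchroman-4,7-diol (racemic, not isolated) | CC1(C)CC(O)c2ccc(O)cc2O1 | intermediate
5 | 2,2-dimethyl-2H-chromen-7-ol | CC1(C)C=Cc2ccc(O)cc2O1 | intermediate
6 | 7-hydroxy-2,2-dimethyl-2H-chromene-6-carbaldehyde | CC1(C)C=Cc2cc(C=O)c(O)cc2O1 | intermediate
7 | 7-(tert-butyldimethylsilyloxy)-2,2-dimethyl-2H-chromene-6-carbaldehyde | CC1(C)C=Cc2cc(C=O)c(O[Si](C)(C)C(C)(C)C)cc2O1 | intermediate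
8 | 7-(tert-butyldimethylsilyloxy)-2,2-dimethyl-2H-chromene-6-carboxylic acid | CC1(C)C=Cc2cc(C(=O)O)c(O[Si](C)(C)C(C)(C)C)cc2O1 | intermediate
9 | 2,4,6-trihydroxybenzaldehyde | O=Cc1c(O)cc(O)cc1O | starting material
10 | 1-bromo-3-methylbut-2-ene | CC(C)=CCBr | starting material
11 | 2,4,6-trihydroxy-3,5-bis(3-methylbut-2-en-1-yl)benzaldehyde | CC(C)=CCc1c(O)c(CC=C(C)C)c(O)c(C=O)c1O | intermediate
12 | 4,6-bis(tert-butyldimethylsilyloxy)-2-hydroxy-3,5-bis(3-methylbut-2-en-1-yl)benzaldehyde | CC(C)=CCc1c(O[Si](C)(C)C(C)(C)C)c(CC=C(C)C)c(O)c(C=O)c1O[Si](C)(C)C(C)(C)C | intermediate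
13 | formyl aryl ester of 12 with 8 | CC(C)=CCc1c(O[Si](C)(C)C(C)(C)C)c(CC=C(C)C)c(OC(=O)c2cc3c(cc2O[Si](C)(C)C(C)(C)C)OC(C)(C)C=C3)c(C=O)c1O[Si](C)(C)C(C)(C)C | intermediate
14 | dimethyl acetal of 13 | CC(C)=CCc1c(O[Si](C)(C)C(C)(C)C)c(CC=C(C)C)c(OC(=O)c2cc3c(cc2O[Si](C)(C)C(C)(C)C)OC(C)(C)C=C3)c(C(OC)OC)c1O[Si](C)(C)C(C)(C)C | intermediate
15 | aryl 1-arylvinyl ether dimethyl acetal (not isolated) | CC(C)=CCc1c(O[Si](C)(C)C(C)(C)C)c(CC=C(C)C)c(OC(=C)c2cc3c(cc2O[Si](C)(C)C(C)(C)C)OC(C)(C)C=C3)c(C(OC)OC)c1O[Si](C)(C)C(C)(C)C | intermediate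
16 | aryl 1-arylvinyl ether aldehyde (achiral key-step precursor) | CC(C)=CCc1c(O[Si](C)(C)C(C)(C)C)c(CC=C(C)C)c(OC(=C)c2cc3c(cc2O[Si](C)(C)C(C)(C)C)OC(C)(C)C=C3)c(C=O)c1O[Si](C)(C)C(C)(C)C | intermediate
17 | (2S)-tris-TBS flavanone | CC(C)=CCc1c(O[Si](C)(C)C(C)(C)C)c(CC=C(C)C)c2c(c1O[Si](C)(C)C(C)(C)C)C(=O)C[C@@H](c1cc3c(cc1O[Si](C)(C)C(C)(C)C)OC(C)(C)C=C3)O2 | intermediate
18 | euchrenone a3, (2S) | CC(C)=CCc1c(O)c(CC=C(C)C)c2c(c1O)C(=O)C[C@@H](c1cc3c(cc1O)OC(C)(C)C=C3)O2 | target

**Step count**
Total step count: 12. Longest linear sequence: 10 steps (steps 1–5, then 8–12).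

**Steps most likely to fail**

1. **Step 11.**
   - Possible failures: decarbonylation of the acyl rhodium hydride at the crowded formyl group; β-aryloxide elimination from the alkyl rhodium intermediate; migration of the prenyl double bonds by rhodium hydride; poor facial selectivity.
   - Fallback, from 16 back to 17, known chemistry: Me2AlCl (CH2Cl2, −78 °C) would promote the polar Prins-type addition of the enol ether carbon C3 to the formyl carbon C4. This is the same ring closure. Loss of a C3 proton would give the racemic 2-aryl-4H-chromen-4-ol F1.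
   - MnO2 (CH2Cl2, rt) would oxidise this doubly activated alcohol to the tris-TBS flavone F2.
   - Copper hydride conjugate reduction (Cu(OAc)2, (S)-DTBM-SEGPHOS, (EtO)2MeSiH, t-BuOH, toluene, 0 °C) is a known enantioselective reaction of 2-substituted chromones. It would set C2 and return to 17.

2. **Step 10.**
   - Possible failures: sluggish methylenation of the doubly ortho-flanked ester, and hydrolysis of the enol ether while the formyl group is unmasked.
   - Fallback, from 7 and 12 back to 16, without ester, acetal or titanium reagent: PhSeCH2Li (from bis(phenylselanyl)methane and n-BuLi, THF, −78 °C) would add to 7 to give the racemic β-hydroxy selenide F3.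
   - Mitsunobu etherification of 12 with it (PPh3, DIAD, toluene, 0 °C) would give the benzylic aryl ether selenide F4.
   - One equivalent of mCPBA (CH2Cl2, −78 °C) would give the selenoxide F5. Its syn-elimination on warming with i-Pr2NH can only take the C2 hydrogen and would deliver 16.

3. **Step 6.**
   - Possible failures: over-alkylation to dearomatised geminal products, and competing O-alkylation.
   - Fallback, from 9 back to 12: selective silylation of the non-chelated para hydroxyl (TBSCl, 1 equiv, imidazole) would give the 4-O-TBS aldehyde F6.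
   - Tsuji–Trost O-alkylation of both ortho hydroxyls with tert-butyl 2-methylbut-3-en-2-yl carbonate (Pd(PPh3)4 as the source of zerovalent palladium, THF, 0 °C) would give the bis(1,1-dimethylallyl) ether F7.
   - A double aromatic Claisen rearrangement (toluene, 100 °C), in which each ether has only one free ortho position, would give the 3,5-diprenyl 2,6-diol F8.
   - Monosilylation (TBSCl, 1 equiv, imidazole) returns to 12.

**Further compounds**
F1 | step 11 | tris-TBS 2-aryl-4H-chromen-4-ol (racemic) | CC(C)=CCc1c(O[Si](C)(C)C(C)(C)C)c(CC=C(C)C)c2c(c1O[Si](C)(C)C(C)(C)C)C(O)C=C(c1cc3c(cc1O[Si](C)(C)C(C)(C)C)OC(C)(C)C=C3)O2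
F2 | step 11 | tris-TBS flavone | CC(C)=CCc1c(O[Si](C)(C)C(C)(C)C)c(CC=C(C)C)c2c(c1O[Si](C)(C)C(C)(C)C)C(=O)C=C(c1cc3c(cc1O[Si](C)(C)C(C)(C)C)OC(C)(C)C=C3)O2
F3 | step 10 | 1-[7-(tert-butyldimethylsilyloxy)-2,2-dimethyl-2H-chromen-6-yl]-2-(phenylselanyl)ethanol (racemic) | CC1(C)C=Cc2cc(C(O)C[Se]c3ccccc3)c(O[Si](C)(C)C(C)(C)C)cc2O1
F4 | step 10 | benzylic aryl ether selenide (racemic) | CC(C)=CCc1c(O[Si](C)(C)C(C)(C)C)c(CC=C(C)C)c(OC(C[Se]c2ccccc2)c2cc3c(cc2O[Si](C)(C)C(C)(C)C)OC(C)(C)C=C3)c(C=O)c1O[Si](C)(C)C(C)(C)C
F5 | step 10 | selenoxide of F4 (stereoisomer mixture) | CC(C)=CCc1c(O[Si](C)(C)C(C)(C)C)c(CC=C(C)C)c(OC(C[Se](=O)c2ccccc2)c2cc3c(cc2O[Si](C)(C)C(C)(C)C)OC(C)(C)C=C3)c(C=O)c1O[Si](C)(C)C(C)(C)C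
F6 | step 6 | 4-(tert-butyldimethylsilyloxy)-2,6-dihydroxybenzaldehyde | O=Cc1c(O)cc(O[Si](C)(C)C(C)(C)C)cc1O
F7 | step 6 | 4-(tert-butyldimethylsilyloxy)-2,6-bis(2-methylbut-3-en-2-yloxy)benzaldehyde | O=Cc1c(OC(C)(C)C=C)cc(O[Si](C)(C)C(C)(C)C)cc1OC(C)(C)C=C
F8 | step 6 | 4-(tert-butyldimethylsilyloxy)-2,6-dihydroxy-3,5-bis(3-methylbut-2-en-1-yl)benzaldehyde | CC(C)=CCc1c(O)c(C=O)c(O)c(CC=C(C)C)c1O[Si](C)(C)C(C)(C)C
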